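**Retrosynthetic overview**

1. The strategy rests on the six-membered carbocycle C1 (quaternary: CH3 and farnesyl)–C2 (C=O)–C3 (CH3)–C4 (enol OH)–C5 (CO2H)–C6 (CH3). It has the alternating oxygenation of a folded polyketide: C5 is a doubly activated methylene carbon, C6 a methyl-ketone carbon, and the quaternary C1 blocks aromatisation.
2. Target ⇐ its 2-(trimethylsilyl)ethyl (TMSE) ester (fluoride) ⇐ open-chain triketo TMSE ester, by Knoevenagel–aldol closure of the C5=C6 bond. This is the only ring and is formed in the penultimate step.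
3. Triketo ester ⇐ oxidation of a silyl-masked carbinol (the future C6 ketone), after γ-carboxylation of a β-diketone dianion, C-acetylation and C-methylation on the other, free methyl ketone. The acyl unit is brought in as acetyl and carboxylated afterwards because a malonyl donor would be more C–H acidic than the ketone it has to acylate.
4. C1 ⇐ ketoreductase desymmetrisation of the two enantiotopic acetyl groups of 3-farnesyl-3-methylpentane-2,4-dione ⇐ C-farnesylation of 3-methylpentane-2,4-dione.

Key step: step 10

Remark: the ketoreductase, chosen by panel screening, is assumed to reduce the acetyl group that leads to the (R) quaternary centre. The (S) carbinol drawn is erased in step 9, so either carbinol epimer would serve. 1,3-Dicarbonyl compounds are drawn as one tautomer, and the labile CH(CH3) centre between two carbonyls is left undefined. "Farnesyl" means (2E,6E)-3,7,11-trimethyldodeca-2,6,10-trien-1-yl throughout.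

**Route**

Step 1
Reactants: 1 3-methylpentane-2,4-dione; 2 (2E,6E)-farnesyl bromide
Product: 3 3-methyl-3-[(2E,6E)-farnesyl]pentane-2,4-dione
Conditions: K2CO3, acetone, reflux
Reagents that add atoms: none
Why: C-alkylation (SN2) of the stabilised enolate of a 2-substituted 1,3-diketone by a primary allylic bromide should give the achiral diketone with two enantiotopic acetyl groups; the E,E geometry is not touched.

Step 2
Reactants: 3 3-methyl-3-[(2E,6E)-farnesyl]pentane-2,4-dione
Product: 4 (3R,4S)-4-hydroxy-3-methyl-3-[(2E,6E)-farnesyl]pentan-2-one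
Conditions: ketoreductase, NADP+ (cat.), i-PrOH, phosphate buffer pH 7, DMSO co-solvent, 30 °C
Reagents that add atoms: none
Why: Enzymatic desymmetrising reduction of a 2,2-disubstituted 1,3-diketone; the enzyme's choice of one enantiotopic acetyl group sets the quaternary centre (R) and its choice of carbonyl face sets the carbinol (S), and reduction of the second, now more hindered ketone is expected to be much slower.

Step 3
Reactants: 4 (3R,4S)-4-hydroxy-3-methyl-3-[(2E,6E)-farnesyl]pentan-2-one
Product: 5 (3R,4S)-3-methyl-4-(triethylsilyloxy)-3-[(2E,6E)-farnesyl]pentan-2-one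
Conditions: TESOTf, 2,6-lutidine, CH2Cl2, −78 °C; aq. NaHCO3
Reagents that add atoms: triethylsilyl trifluoromethanesulfonate, CC[Si](CC)(CC)OS(=O)(=O)C(F)(F)F
Why: Silyl triflate silylation of a hindered secondary alcohol; the ether blocks retro-aldol cleavage and O-acylation in the enolate steps, and low temperature keeps the ketone from being silylated.

Step 4
Reactants: 5 (3R,4S)-3-methyl-4-(triethylsilyloxy)-3-[(2E,6E)-farnesyl]pentan-2-one
Product: 6 (4R,5S)-4-methyl-5-(triethylsilyloxy)-4-[(2E,6E)-farnesyl]hexan-3-one
Conditions: LDA (commercial solution), THF, −78 °C; then MeI, −78 → −30 °C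
Reagents that add atoms: iodomethane, CI
Why: The ketone can enolise only toward its methyl group because the other α-carbon is quaternary, so kinetic lithium enolate formation and SN2 methylation should give the ethyl ketone; low temperature limits a second methylation.

Step 5
Reactants: 6 (4R,5S)-4-methyl-5-(triethylsilyloxy)-4-[(2E,6E)-farnesyl]hexan-3-one
Product: 7 (5R,6S)-3,5-dimethyl-6-(triethylsilyloxy)-5-[(2E,6E)-farnesyl]heptane-2,4-dione (C3 epimers and enol tautomers)
Conditions: MgBr2·OEt2, i-Pr2NEt, 1-acetylbenzotriazole, CH2Cl2, rt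
Reagents that add atoms: 1-acetyl-1H-benzotriazole, CC(=O)n1nnc2ccccc12
Why: Soft-enolisation Claisen-type C-acylation: the magnesium enolate of the only enolisable position is acetylated by the N-acylbenzotriazole, and the product is held as a magnesium diketonate that is not acylated further; the new CH(CH3) centre is labile and becomes sp2 in step 10.

Step 6
Reactants: 8 1,1'-carbonyldiimidazole; 9 2-(trimethylsilyl)ethanol
Product: 10 2-(trimethylsilyl)ethyl 1H-imidazole-1-carboxylate
Conditions: CH2Cl2, rt
Reagents that add atoms: none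
Why: Alcoholysis of carbonyldiimidazole stops at the alkyl imidazole-1-carboxylate, an alkoxycarbonyl donor for carbanions that has no acidic C–H.

Step 7
Reactants: 7 (5R,6S)-3,5-dimethyl-6-(triethylsilyloxy)-5-[(2E,6E)-farnesyl]heptane-2,4-dione; 10 2-(trimethylsilyl)ethyl 1H-imidazole-1-carboxylate
Product: 11 2-(trimethylsilyl)ethyl (6R,8E,12E)-4,6,9,13,17-pentamethyl-3,5-dioxo-6-[(1S)-1-(triethylsilyloxy)ethyl]octadeca-8,12,16-trienoate
Conditions: LDA (3 equiv), THF, −78 → 0 °C; then 10, −78 → −30 °C; aq. NH4Cl
Reagents that add atoms: none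
Why: γ-Carboxylation of a β-diketone dianion: the terminal, last-formed carbanion is the most nucleophilic site and should be acylated by the imidazole carboxylate (Claisen-type), the third equivalent of base covering the more acidic β,δ-diketo ester that forms.

Step 8
Reactants: 11 2-(trimethylsilyl)ethyl (6R,8E,12E)-4,6,9,13,17-pentamethyl-3,5-dioxo-6-[(1S)-1-(triethylsilyloxy)ethyl]octadeca-8,12,16-trienoate
Product: 12 2-(trimethylsilyl)ethyl (6R,8E,12E)-6-[(1S)-1-hydroxyethyl]-4,6,9,13,17-pentamethyl-3,5-dioxooctadeca-8,12,16-trienoate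
Conditions: HF·pyridine, pyridine, THF, 0 °C; crude product taken on at once
Reagents that add atoms: none
Why: Buffered HF·pyridine cleaves the triethylsilyl ether while the TMSE ester, which needs free fluoride, should survive; pyridine buffering and low temperature are meant to keep the liberated hydroxyl from closing onto the C3 carbonyl.

Step 9
Reactants: 12 2-(trimethylsilyl)ethyl (6R,8E,12E)-6-[(1S)-1-hydroxyethyl]-4,6,9,13,17-pentamethyl-3,5-dioxooctadeca-8,12,16-trienoate
Product: 13 2-(trimethylsilyl)ethyl (6R,8E,12E)-6-acetyl-4,6,9,13,17-pentamethyl-3,5-dioxooctadeca-8,12,16-trienoate (drawn as its 3-enol)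
Conditions: Dess–Martin periodinane, NaHCO3, CH2Cl2, 0 °C → rt
Reagents that add atoms: none
Why: Dess–Martin oxidation of the secondary alcohol to the methyl ketone under buffered, near-neutral conditions; the carbinol stereocentre is erased and the quaternary centre, which has no α-hydrogen, cannot epimerise.

Step 10
Reactants: 13 2-(trimethylsilyl)ethyl (6R,8E,12E)-6-acetyl-4,6,9,13,17-pentamethyl-3,5-dioxooctadeca-8,12,16-trienoate
Product: 15 2-(trimethylsilyl)ethyl (3R)-3-[(2E,6E)-farnesyl]-6-hydroxy-2,3,5-trimethyl-4-oxocyclohexa-1,5-diene-1-carboxylate, via 2-(trimethylsilyl)ethyl (3R)-3-[(2E,6E)-farnesyl]-2-hydroxy-2,3,5-trimethyl-4,6-dioxocyclohexane-1-carboxylate 14 (not isolated)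
Conditions: MgBr2·OEt2, i-Pr2NEt, CH2Cl2, 0 °C → rt (40 °C if dehydration is slow); pH 4 buffer work-up
Reagents that add atoms: none
Why: The amine deprotonates the magnesium-chelated β-keto ester at chain C2 (ring C5), this enolate adds to the magnesium-activated methyl ketone (ring C6) to give aldol 14, and E1cB loss of water followed by enolisation at ring C4 should give the chelated vinylogous acid 15 as a thermodynamic sink. The closest known reaction type is the base-mediated intramolecular aldol condensation of β,δ-diketo esters onto a terminal ketone used in biomimetic resorcylate synthesis, here halted at the dienone because ring C1 is quaternary. The single ring is closed in a 6-(enolendo)-exo-trig mode. No stereocentre is formed: C1 was set in step 2, carries no acidic hydrogen and is not involved in any bond change. The step needs chemoselectivity for C-attack on the ketone over O-attack on the ester (pyranone formation) and over retro-Claisen cleavage at C1. Chelation of the dicarbonyl unit, a non-nucleophilic amine, exclusion of water and alkoxide, and the far greater acidity of the active methylene than of the acetyl CH3 are expected to secure it, and the Claisen mode is structurally impossible.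

Step 11
Reactants: 15 2-(trimethylsilyl)ethyl (3R)-3-[(2E,6E)-farnesyl]-6-hydroxy-2,3,5-trimethyl-4-oxocyclohexa-1,5-diene-1-carboxylate
Product: 16 (3R)-6-hydroxy-2,3,5-trimethyl-4-oxo-3-[(2E,6E)-3,7,11-trimethyldodeca-2,6,10-trien-1-yl]cyclohexa-1,5-diene-1-carboxylic acid
Conditions: TBAF, THF, 0 °C → rt; then cold 0.5 M HCl to pH 3
Reagents that add atoms: none
Why: Fluoride attack at silicon and β-elimination (loss of ethene and fluorotrimethylsilane) free the carboxylate without hydroxide or heat, so the vinylogous β-keto acid should not decarboxylate and the C1 centre is untouched.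

**Compound list**

1 | 3-methylpentane-2,4-dione | CC(=O)C(C)C(C)=O | starting material
2 | (2E,6E)-farnesyl bromide | CC(C)=CCC/C(C)=C/CC/C(C)=C/CBr | starting material
3 | 3-methyl-3-[(2E,6E)-farnesyl]pentane-2,4-dione | CC(C)=CCC/C(C)=C/CC/C(C)=C/CC(C)(C(C)=O)C(C)=O | intermediate
4 | (3R,4S)-4-hydroxy-3-methyl-3-[(2E,6E)-farnesyl]pentan-2-one | CC(C)=CCC/C(C)=C/CC/C(C)=C/C[C@](C)([C@H](C)O)C(C)=O | intermediate
5 | (3R,4S)-3-methyl-4-(triethylsilyloxy)-3-[(2E,6E)-farnesyl]pentan-2-one | CC(C)=CCC/C(C)=C/CC/C(C)=C/C[C@](C)([C@H](C)O[Si](CC)(CC)CC)C(C)=O | intermediate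
6 | (4R,5S)-4-methyl-5-(triethylsilyloxy)-4-[(2E,6E)-farnesyl]hexan-3-one | CC(C)=CCC/C(C)=C/CC/C(C)=C/C[C@](C)([C@H](C)O[Si](CC)(CC)CC)C(=O)CC | intermediate
7 | (5R,6S)-3,5-dimethyl-6-(triethylsilyloxy)-5-[(2E,6E)-farnesyl]heptane-2,4-dione | CC(C)=CCC/C(C)=C/CC/C(C)=C/C[C@](C)([C@H](C)O[Si](CC)(CC)CC)C(=O)C(C)C(C)=O | intermediate
8 | 1,1'-carbonyldiimidazole | O=C(n1ccnc1)n1ccnc1 | starting material
9 | 2-(trimethylsilyl)ethanol | C[Si](C)(C)CCO | starting material
10 | 2-(trimethylsilyl)ethyl 1H-imidazole-1-carboxylate | C[Si](C)(C)CCOC(=O)n1ccnc1 | intermediate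
11 | 2-(trimethylsilyl)ethyl (6R,8E,12E)-4,6,9,13,17-pentamethyl-3,5-dioxo-6-[(1S)-1-(triethylsilyloxy)ethyl]octadeca-8,12,16-trienoate | CC(C)=CCC/C(C)=C/CC/C(C)=C/C[C@](C)([C@H](C)O[Si](CC)(CC)CC)C(=O)C(C)C(=O)CC(=O)OCC[Si](C)(C)C | intermediate
12 | 2-(trimethylsilyl)ethyl (6R,8E,12E)-6-[(1S)-1-hydroxyethyl]-4,6,9,13,17-pentamethyl-3,5-dioxooctadeca-8,12,16-trienoate | CC(C)=CCC/C(C)=C/CC/C(C)=C/C[C@](C)([C@H](C)O)C(=O)C(C)C(=O)CC(=O)OCC[Si](C)(C)C | intermediate
13 | 2-(trimethylsilyl)ethyl (6R,8E,12E)-6-acetyl-4,6,9,13,17-pentamethyl-3,5-dioxooctadeca-8,12,16-trienoate (3-enol drawn) | CC(C)=CCC/C(C)=C/CC/C(C)=C/C[C@](C)(C(C)=O)C(=O)/C(C)=C(\O)CC(=O)OCC[Si](C)(C)C | intermediate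
14 | 2-(trimethylsilyl)ethyl (3R)-3-[(2E,6E)-farnesyl]-2-hydroxy-2,3,5-trimethyl-4,6-dioxocyclohexane-1-carboxylate (aldol adduct, mixture at C1, C2, C5) | CC(C)=CCC/C(C)=C/CC/C(C)=C/C[C@@]1(C)C(=O)C(C)C(=O)C(C(=O)OCC[Si](C)(C)C)C1(C)O | intermediate
15 | 2-(trimethylsilyl)ethyl (3R)-3-[(2E,6E)-farnesyl]-6-hydroxy-2,3,5-trimethyl-4-oxocyclohexa-1,5-diene-1-carboxylate | CC(C)=CCC/C(C)=C/CC/C(C)=C/C[C@@]1(C)C(=O)C(C)=C(O)C(C(=O)OCC[Si](C)(C)C)=C1C | intermediate
16 | (3R)-6-hydroxy-2,3,5-trimethyl-4-oxo-3-[(2E,6E)-3,7,11-trimethyldodeca-2,6,10-trien-1-yl]cyclohexa-1,5-diene-1-carboxylic acid | CC(C)=CCC/C(C)=C/CC/C(C)=C/C[C@@]1(C)C(=O)C(C)=C(O)C(C(=O)O)=C1C | target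

**Step count**

Total steps: 11. Longest linear sequence: 10 (steps 1–5 and 7–11).

**Steps most likely to fail**

1. Step 10. The enol oxygen may attack the ester instead of carbon attacking the ketone (lactonisation with loss of the silyl alcohol), the non-enolisable 1,3-diketone at C1 may be cleaved by retro-Claisen deacetylation, or the sequence may stall at the aldol stage on the hindered ketone. Fallback: setting out from 13, the TMSE ester would be cleaved first with TBAF in THF at 0 °C to give (6R,8E,12E)-6-acetyl-4,6,9,13,17-pentamethyl-3,5-dioxooctadeca-8,12,16-trienoic acid F1 as its carboxylate. The solution would then be diluted into aqueous buffer at pH 8–9 and room temperature. A carboxylate cannot be lactonised, and aldol closure of 3,5,7-triketo carboxylates in water is the classical resorcylate mode. Cold acidification would give 16 directly, where the fallback rejoins the route.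

2. Step 2. The very lipophilic substrate may turn over poorly, the enzyme may select the wrong enantiotopic acetyl group, or reduction may run on to the diol. Fallback: setting out from 3, a CBS reduction ((R)-2-methyl-CBS-oxazaborolidine, catecholborane, toluene, −78 °C, one equivalent of hydride) would fix the carbinol as (S) by reagent control. It would give 4 together with its C3 epimer, (3S,4S)-4-hydroxy-3-methyl-3-[(2E,6E)-farnesyl]pentan-2-one F2. The two diastereomers would be separated by chromatography and F2 oxidised back to 3 with Dess–Martin periodinane for recycling. The route is rejoined at 4.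

3. Step 8. Under the acidic fluoride source the liberated hydroxyl may add to the C3 carbonyl and dehydrate to a dihydropyranone, or the TMSE ester may be partly lost. Fallback: setting out from 7, the silyl ether would be removed with TBAF in THF at 0 °C, before any fluoride-labile ester is present and with the β-diketone held as its enolate, to give (5R,6S)-6-hydroxy-3,5-dimethyl-5-[(2E,6E)-farnesyl]heptane-2,4-dione F3. Its trianion (LDA, 3.3 equiv, THF, −78 → 0 °C) would then be carboxylated at the terminal carbanion, the most nucleophilic site, with one equivalent of 10 and worked up at pH 7. This gives 12 without any exposure to acid, and the route is rejoined at 12 for step 9.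

**Further compounds**

F1 | step 10 | (6R,8E,12E)-6-acetyl-4,6,9,13,17-pentamethyl-3,5-dioxooctadeca-8,12,16-trienoic acid | CC(C)=CCC/C(C)=C/CC/C(C)=C/C[C@](C)(C(C)=O)C(=O)C(C)C(=O)CC(=O)O
F2 | step 2 | (3S,4S)-4-hydroxy-3-methyl-3-[(2E,6E)-farnesyl]pentan-2-one | CC(C)=CCC/C(C)=C/CC/C(C)=C/C[C@@](C)([C@H](C)O)C(C)=O
F3 | step 8 | (5R,6S)-6-hydroxy-3,5-dimethyl-5-[(2E,6E)-farnesyl]heptane-2,4-dione | CC(C)=CCC/C(C)=C/CC/C(C)=C/C[C@](C)([C@H](C)O)C(=O)C(C)C(C)=O
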